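Ring carbons are numbered C1–C10 along the target SMILES (ring A: C1–C7; ring B: C6–C10). Ring A hides a δ-hydroxy enone: once C1 is a ketone, the C2=C3 alkene relays its enol reactivity to C4, which sits next to the C5 carbinol. The route therefore rests on breaking C4–C5, which unfolds ring A onto a trans-1,2-disubstituted cyclopentane (ring B) carrying C6, C7 and C10 in final form. The key step, an intramolecular vinylogous Mukaiyama aldol addition, forms the seven-membered ring, the C5 stereocentre and the cis C2=C3 alkene at once. Its precursor carries a (1E)-silyl dienol ether (C1–C4) on C7 and the C5 aldehyde on C6.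

Key step: step 13

Remarks on the chemistry:
- β is the face of ring B that carries the C7 methyl group, α the opposite face; bicyclic compounds are named with the route numbering.
- Only a (1E)-dienol ether, with C3 cis to C7 across C1=C2, can bring C4 to C5. The (1Z) isomer, which γ-deprotonation of a 3-methylbut-2-enoyl ketone would give, would need a trans double bond inside the forming seven-membered ring and is taken as unproductive. The (1E) isomer is therefore built stereospecifically in steps 8–10.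
- C1 enters as a 1-(trimethylsilyl)ethenyl group, far bulkier than methyl, so that C6 is functionalised trans to it.

Step 1
Reactants: 1 3-methylcyclopent-2-en-1-one; 2 ethynyl(trimethyl)silane
Product: 5 trimethyl{[(3S)-3-methyl-3-(1-trimethylsilylethenyl)cyclopent-1-en-1-yl]oxy}silane, via vinylalane 3 (not isolated), via aluminium enolate 4 (not isolated)
Conditions: 2, i-Bu2AlH, hexane, 55 °C; then 1, Cu(OTf)2 (5 mol %), chiral sulfonate-bearing imidazolinium salt (NHC precursor, 5 mol %), THF, −30 °C; then Me3SiOTf, −30 → 0 °C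
Reagents that add atoms: trimethylsilyl trifluoromethanesulfonate, C[Si](C)(C)OS(=O)(=O)C(F)(F)F
Why: Copper-catalysed enantioselective conjugate addition of a 1-silylvinylalane (from hydroalumination of 2) to a β-methyl cyclic enone is an established route to quaternary carbons in five-membered rings, the ligand antipode being chosen to set C7 as drawn, and O-silylation of the aluminium enolate stores the enolate regiochemistry at C6.

Step 2
Reactants: 5 trimethyl{[(3S)-3-methyl-3-(1-trimethylsilylethenyl)cyclopent-1-en-1-yl]oxy}silane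
Product: 6 (2S,3S)-2-(hydroxymethyl)-3-methyl-3-(1-trimethylsilylethenyl)cyclopentan-1-one
Conditions: aq. HCHO (37 %), Sc(OTf)3 (10 mol %), THF, 22 °C
Reagents that add atoms: formaldehyde, C=O
Why: Lewis-acid-catalysed Mukaiyama aldol addition (hydroxymethylation) in aqueous medium; formaldehyde enters C6 anti to the bulky silylvinyl group on C7, so the CH2OH group ends cis to the C7 methyl group, which is also the more stable arrangement at this enolisable centre.

Step 3
Reactants: 6 (2S,3S)-2-(hydroxymethyl)-3-methyl-3-(1-trimethylsilylethenyl)cyclopentan-1-one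
Product: 7 [(1S,2S)-2-methyl-5-oxo-2-(1-trimethylsilylethenyl)cyclopentyl]methyl 2,2-dimethylpropanoate
Conditions: t-BuCOCl, pyridine, DMAP (cat.), CH2Cl2, 0 °C
Reagents that add atoms: pivaloyl chloride, CC(C)(C)C(=O)Cl
Why: Nucleophile-catalysed acylation of the primary alcohol; the pivalate has no α-hydrogen, resists the organometallic and amide-base steps ahead and leaves later with a hydride reagent that spares silyl enol ethers.

Step 4
Reactants: 7 [(1S,2S)-2-methyl-5-oxo-2-(1-trimethylsilylethenyl)cyclopentyl]methyl 2,2-dimethylpropanoate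
Product: 8 [(1S,2S,5R)-5-hydroxy-2-methyl-5-(propan-2-yl)-2-(1-trimethylsilylethenyl)cyclopentyl]methyl 2,2-dimethylpropanoate
Conditions: i-PrMgCl, CeCl3, THF, −78 °C; aq. NH4Cl
Reagents that add atoms: isopropylmagnesium chloride, CC(C)[Mg]Cl
Why: Organocerium 1,2-addition, which keeps enolisation, β-elimination of pivalate and β-hydride reduction in check; the reagent attacks the cyclopentanone anti to the adjacent C6 substituent (α face, the β face being further shielded by the C7 methyl group), giving the C10 β-hydroxyl and α-isopropyl groups.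

Step 5
Reactants: 8 [(1S,2S,5R)-5-hydroxy-2-methyl-5-(propan-2-yl)-2-(1-trimethylsilylethenyl)cyclopentyl]methyl 2,2-dimethylpropanoate
Product: 9 [(1S,2S,5R)-2-methyl-5-(propan-2-yl)-5-(triethylsilyloxy)-2-(1-trimethylsilylethenyl)cyclopentyl]methyl 2,2-dimethylpropanoate
Conditions: Et3SiOTf, 2,6-lutidine, CH2Cl2, −78 → 22 °C
Reagents that add atoms: triethylsilyl trifluoromethanesulfonate, CC[Si](CC)(CC)OS(=O)(=O)C(F)(F)F
Why: Silylation with a silyl triflate is the standard way to cap a hindered tertiary alcohol, which must be masked because a free β-hydroxyl would quench the Lewis acid and protonate the dienol ether in the key step.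

Step 6
Reactants: 9 [(1S,2S,5R)-2-methyl-5-(propan-2-yl)-5-(triethylsilyloxy)-2-(1-trimethylsilylethenyl)cyclopentyl]methyl 2,2-dimethylpropanoate
Product: 10 [(1S,2S,5R)-2-(1-iodoethenyl)-2-methyl-5-(propan-2-yl)-5-(triethylsilyloxy)cyclopentyl]methyl 2,2-dimethylpropanoate
Conditions: NIS, MeCN, 0 → 22 °C
Reagents that add atoms: N-iodosuccinimide, O=C1CCC(=O)N1I
Why: Electrophilic ipso-iododesilylation of the vinylsilane, in which the β-silyl cation formed on attack of iodine at the silicon-bearing carbon loses the silyl group to give the 2-iodoalkene.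

Step 7
Reactants: 10 [(1S,2S,5R)-2-(1-iodoethenyl)-2-methyl-5-(propan-2-yl)-5-(triethylsilyloxy)cyclopentyl]methyl 2,2-dimethylpropanoate
Product: 11 [(1S,2S,5R)-2-ethynyl-2-methyl-5-(propan-2-yl)-5-(triethylsilyloxy)cyclopentyl]methyl 2,2-dimethylpropanoate
Conditions: LiN(i-Pr)2 (2.5 equiv), THF, −78 → 0 °C; aq. NH4Cl
Reagents that add atoms: none
Why: Base-induced anti elimination of hydrogen iodide (dehydrohalogenation of a 2-haloalkene) gives the terminal alkyne, and because C7 is quaternary no allene can form and the hindered pivalate is not attacked by the amide base.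

Step 8
Reactants: 11 [(1S,2S,5R)-2-ethynyl-2-methyl-5-(propan-2-yl)-5-(triethylsilyloxy)cyclopentyl]methyl 2,2-dimethylpropanoate
Product: 12 [(1S,2S,5R)-2-[(E)-1-acetoxy-2-iodoethenyl]-2-methyl-5-(propan-2-yl)-5-(triethylsilyloxy)cyclopentyl]methyl 2,2-dimethylpropanoate
Conditions: NIS, AcOH, CH2Cl2, 0 → 22 °C, dark
Reagents that add atoms: N-iodosuccinimide, O=C1CCC(=O)N1I; acetic acid, CC(=O)O
Why: Electrophilic iodoacetoxylation of the terminal alkyne, in which acetate opens the iodonium ion at the substituted carbon from the side opposite to iodine, so that this anti addition places iodine cis to C7 and fixes the geometry of the later C1=C2 bond.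

Step 9
Reactants: 12 [(1S,2S,5R)-2-[(E)-1-acetoxy-2-iodoethenyl]-2-methyl-5-(propan-2-yl)-5-(triethylsilyloxy)cyclopentyl]methyl 2,2-dimethylpropanoate; 13 tributyl(prop-1-en-2-yl)stannane
Product: 14 [(1S,2S,5R)-2-[(1E)-1-acetoxy-3-methylbuta-1,3-dien-1-yl]-2-methyl-5-(propan-2-yl)-5-(triethylsilyloxy)cyclopentyl]methyl 2,2-dimethylpropanoate
Conditions: Pd(PPh3)4 (5 mol %), CuI (10 mol %), DMF, 45 °C
Reagents that add atoms: none
Why: Stille coupling of the alkenyl iodide proceeds with retention of the alkene geometry and brings in C3, C4 and the C3 methyl group, giving the (1E)-dienol acetate with C3 cis to C7.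

Step 10
Reactants: 14 [(1S,2S,5R)-2-[(1E)-1-acetoxy-3-methylbuta-1,3-dien-1-yl]-2-methyl-5-(propan-2-yl)-5-(triethylsilyloxy)cyclopentyl]methyl 2,2-dimethylpropanoate
Product: 16 [(1S,2S,5R)-2-[(1E)-1-(tert-butyldimethylsilyloxy)-3-methylbuta-1,3-dien-1-yl]-2-methyl-5-(propan-2-yl)-5-(triethylsilyloxy)cyclopentyl]methyl 2,2-dimethylpropanoate, via lithium dienolate 15 (not isolated)
Conditions: MeLi (2.1 equiv), THF, −78 → −40 °C; then t-BuMe2SiCl, DMPU, −78 → 0 °C
Reagents that add atoms: tert-butyl(chloro)dimethylsilane, CC(C)(C)[Si](C)(C)Cl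
Why: Cleavage of an enol acetate with methyllithium gives the lithium enolate with unchanged double-bond geometry, and O-silylation of this dienolate in a dipolar cosolvent gives the (1E)-silyl dienol ether, while the hindered pivalate survives at low temperature.

Step 11
Reactants: 16 [(1S,2S,5R)-2-[(1E)-1-(tert-butyldimethylsilyloxy)-3-methylbuta-1,3-dien-1-yl]-2-methyl-5-(propan-2-yl)-5-(triethylsilyloxy)cyclopentyl]methyl 2,2-dimethylpropanoate
Product: 17 {(1S,2S,5R)-2-[(1E)-1-(tert-butyldimethylsilyloxy)-3-methylbuta-1,3-dien-1-yl]-2-methyl-5-(propan-2-yl)-5-(triethylsilyloxy)cyclopentyl}methanol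
Conditions: i-Bu2AlH, CH2Cl2, −78 °C; aq. potassium sodium tartrate
Reagents that add atoms: none
Why: Reductive cleavage of the pivalate with an aluminium hydride leaves both silyl ethers and the dienol ether untouched, and the neutral tartrate work-up avoids acid that would hydrolyse the dienol ether.

Step 12
Reactants: 17 {(1S,2S,5R)-2-[(1E)-1-(tert-butyldimethylsilyloxy)-3-methylbuta-1,3-dien-1-yl]-2-methyl-5-(propan-2-yl)-5-(triethylsilyloxy)cyclopentyl}methanol
Product: 18 (1R,2S,5R)-2-[(1E)-1-(tert-butyldimethylsilyloxy)-3-methylbuta-1,3-dien-1-yl]-2-methyl-5-(propan-2-yl)-5-(triethylsilyloxy)cyclopentane-1-carbaldehyde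
Conditions: Dess–Martin periodinane, pyridine, CH2Cl2, 0 → 22 °C
Reagents that add atoms: none
Why: Dess–Martin oxidation buffered with pyridine gives the aldehyde under conditions too mild to hydrolyse the dienol ether or to epimerise the C6 centre next to the new carbonyl group.

Step 13
Reactants: 18 (1R,2S,5R)-2-[(1E)-1-(tert-butyldimethylsilyloxy)-3-methylbuta-1,3-dien-1-yl]-2-methyl-5-(propan-2-yl)-5-(triethylsilyloxy)cyclopentane-1-carbaldehyde
Product: 20 ring A hydroxy enone (5S,6S,7S,10R)-5-hydroxy-3,7-dimethyl-10-(propan-2-yl)-10-(triethylsilyloxy)bicyclo[5.3.0]dec-2-en-1-one, via difluoroboryl aldolate 19 (not isolated)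
Conditions: BF3·OEt2 (1.2 equiv), CH2Cl2 (0.002 M), −78 °C; aq. NaHCO3
Reagents that add atoms: none
Why: BF3 activates the C5 aldehyde and the diene terminus C4 of the 2-siloxydiene adds to it through an open transition state, after which the silyl oxocarbenium ion at C1 gives up its silyl group to fluoride and the C1 ketone returns; the closest known reaction type is the Lewis-acid-mediated intramolecular vinylogous Mukaiyama aldol addition. Ring A closes in the 7-(enolendo)-exo-trig mode, both diene double bonds lying inside the forming ring, so the new C2=C3 alkene can only be cis. The new C5 stereocentre is controlled by C6 and the trans ring fusion: in the half-chair-like transition state the BF3-bound oxygen takes the pseudo-equatorial site, which puts the C5 oxygen on the α face. The step needs attack through C4 and not C2, and this is secured by the (1E) geometry, which holds C3 and C4 on the C7 side of C1=C2, and by the trans-1,2 pattern on ring B, under which C2 attack would have to build a trans-fused bicyclo[3.3.0]octanone. Low temperature and the absence of base leave the enolisable C6 centre intact, and high dilution holds back intermolecular addition.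

Step 14
Reactants: 20 ring A hydroxy enone; 21 3,4-dimethoxybenzoyl chloride
Product: 22 (5S,6S,7S,10R)-5-(3,4-dimethoxybenzoyloxy)-3,7-dimethyl-10-(propan-2-yl)-10-(triethylsilyloxy)bicyclo[5.3.0]dec-2-en-1-one
Conditions: pyridine, DMAP, CH2Cl2, 22 °C
Reagents that add atoms: none
Why: DMAP-catalysed acylation of the only free hydroxyl group installs the veratrate with retention at C5, the tertiary C10 oxygen being silylated.

Step 15
Reactants: 22 (5S,6S,7S,10R)-5-(3,4-dimethoxybenzoyloxy)-3,7-dimethyl-10-(propan-2-yl)-10-(triethylsilyloxy)bicyclo[5.3.0]dec-2-en-1-one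
Product: 23 (1R,5S,6S,7S,10R)-5-(3,4-dimethoxybenzoyloxy)-3,7-dimethyl-10-(propan-2-yl)-10-(triethylsilyloxy)bicyclo[5.3.0]dec-2-en-1-ol
Conditions: LiBH(s-Bu)3, THF, −78 °C; aq. NH4Cl
Reagents that add atoms: none
Why: 1,2-Reduction of the β,β-disubstituted enone with a bulky trialkylborohydride, which is expected to avoid the axial path on the α face past H-6 and to deliver hydride along the pseudo-equatorial path on the β face, giving the pseudo-axial α alcohol at C1 while the aryl ester is left alone at this temperature.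

Step 16
Reactants: 23 (1R,5S,6S,7S,10R)-5-(3,4-dimethoxybenzoyloxy)-3,7-dimethyl-10-(propan-2-yl)-10-(triethylsilyloxy)bicyclo[5.3.0]dec-2-en-1-ol; 24 angelic acid
Product: 26 (1R,5S,6S,7S,10R)-5-(3,4-dimethoxybenzoyloxy)-3,7-dimethyl-10-(propan-2-yl)-10-(triethylsilyloxy)bicyclo[5.3.0]dec-2-en-1-yl (Z)-2-methylbut-2-enoate, via mixed anhydride 25 (not isolated)
Conditions: 24, 2,4,6-Cl3C6H2COCl, Et3N, PhMe, 22 °C; then 23, 80 °C
Reagents that add atoms: none
Why: Yamaguchi esterification through the mixed 2,4,6-trichlorobenzoic anhydride acylates hindered secondary alcohols without nucleophilic catalysts that isomerise angelates to tiglates, and the C1 configuration is kept because the C–O bond is not broken.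

Step 17
Reactants: 26 (1R,5S,6S,7S,10R)-5-(3,4-dimethoxybenzoyloxy)-3,7-dimethyl-10-(propan-2-yl)-10-(triethylsilyloxy)bicyclo[5.3.0]dec-2-en-1-yl (Z)-2-methylbut-2-enoate
Product: 27 target CNP0142353.1
Conditions: HF·pyridine, pyridine, THF, 0 → 22 °C
Reagents that add atoms: none
Why: Fluoride-mediated desilylation under buffered conditions removes the tertiary triethylsilyl ether without touching the two esters or the allylic C1–O bond.

Compound list

1 | 3-methylcyclopent-2-en-1-one | CC1=CC(=O)CC1 | starting material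
2 | ethynyl(trimethyl)silane | C#C[Si](C)(C)C | starting material
3 | bis(2-methylpropyl)[1-(trimethylsilyl)ethenyl]alumane | C=C([Al](CC(C)C)CC(C)C)[Si](C)(C)C | intermediate
4 | bis(2-methylpropyl){[(3S)-3-methyl-3-(1-trimethylsilylethenyl)cyclopent-1-en-1-yl]oxy}alumane | C=C([Si](C)(C)C)[C@@]1(C)CCC(O[Al](CC(C)C)CC(C)C)=C1 | intermediate
5 | trimethyl{[(3S)-3-methyl-3-(1-trimethylsilylethenyl)cyclopent-1-en-1-yl]oxy}silane | C=C([Si](C)(C)C)[C@@]1(C)CCC(O[Si](C)(C)C)=C1 | intermediate
6 | (2S,3S)-2-(hydroxymethyl)-3-methyl-3-(1-trimethylsilylethenyl)cyclopentan-1-one (CH2OH cis to the ring methyl) | C=C([Si](C)(C)C)[C@@]1(C)CCC(=O)[C@@H]1CO | intermediate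
7 | [(1S,2S)-2-methyl-5-oxo-2-(1-trimethylsilylethenyl)cyclopentyl]methyl 2,2-dimethylpropanoate | C=C([Si](C)(C)C)[C@@]1(C)CCC(=O)[C@@H]1COC(=O)C(C)(C)C | intermediate
8 | [(1S,2S,5R)-5-hydroxy-2-methyl-5-(propan-2-yl)-2-(1-trimethylsilylethenyl)cyclopentyl]methyl 2,2-dimethylpropanoate (C10 β-OH, α-isopropyl) | C=C([Si](C)(C)C)[C@@]1(C)CC[C@@](O)(C(C)C)[C@@H]1COC(=O)C(C)(C)C | intermediate
9 | [(1S,2S,5R)-2-methyl-5-(propan-2-yl)-5-(triethylsilyloxy)-2-(1-trimethylsilylethenyl)cyclopentyl]methyl 2,2-dimethylpropanoate | C=C([Si](C)(C)C)[C@@]1(C)CC[C@@](O[Si](CC)(CC)CC)(C(C)C)[C@@H]1COC(=O)C(C)(C)C | intermediate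
10 | [(1S,2S,5R)-2-(1-iodoethenyl)-2-methyl-5-(propan-2-yl)-5-(triethylsilyloxy)cyclopentyl]methyl 2,2-dimethylpropanoate | C=C(I)[C@@]1(C)CC[C@@](O[Si](CC)(CC)CC)(C(C)C)[C@@H]1COC(=O)C(C)(C)C | intermediate
11 | [(1S,2S,5R)-2-ethynyl-2-methyl-5-(propan-2-yl)-5-(triethylsilyloxy)cyclopentyl]methyl 2,2-dimethylpropanoate | C#C[C@@]1(C)CC[C@@](O[Si](CC)(CC)CC)(C(C)C)[C@@H]1COC(=O)C(C)(C)C | intermediate
12 | [(1S,2S,5R)-2-[(E)-1-acetoxy-2-iodoethenyl]-2-methyl-5-(propan-2-yl)-5-(triethylsilyloxy)cyclopentyl]methyl 2,2-dimethylpropanoate (iodine cis to C7) | I/C=C(/OC(C)=O)[C@@]1(C)CC[C@@](O[Si](CC)(CC)CC)(C(C)C)[C@@H]1COC(=O)C(C)(C)C | intermediate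
13 | tributyl(prop-1-en-2-yl)stannane | CC(=C)[Sn](CCCC)(CCCC)CCCC | starting material
14 | [(1S,2S,5R)-2-[(1E)-1-acetoxy-3-methylbuta-1,3-dien-1-yl]-2-methyl-5-(propan-2-yl)-5-(triethylsilyloxy)cyclopentyl]methyl 2,2-dimethylpropanoate | C=C(C)/C=C(/OC(C)=O)[C@@]1(C)CC[C@@](O[Si](CC)(CC)CC)(C(C)C)[C@@H]1COC(=O)C(C)(C)C | intermediate
15 | lithium (1E)-dienolate of the C1 ketone (pivalate and triethylsilyl ether as in 14) | C=C(C)/C=C(/O[Li])[C@@]1(C)CC[C@@](O[Si](CC)(CC)CC)(C(C)C)[C@@H]1COC(=O)C(C)(C)C | intermediate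
16 | [(1S,2S,5R)-2-[(1E)-1-(tert-butyldimethylsilyloxy)-3-methylbuta-1,3-dien-1-yl]-2-methyl-5-(propan-2-yl)-5-(triethylsilyloxy)cyclopentyl]methyl 2,2-dimethylpropanoate | C=C(C)/C=C(/O[Si](C)(C)C(C)(C)C)[C@@]1(C)CC[C@@](O[Si](CC)(CC)CC)(C(C)C)[C@@H]1COC(=O)C(C)(C)C | intermediate
17 | {(1S,2S,5R)-2-[(1E)-1-(tert-butyldimethylsilyloxy)-3-methylbuta-1,3-dien-1-yl]-2-methyl-5-(propan-2-yl)-5-(triethylsilyloxy)cyclopentyl}methanol | C=C(C)/C=C(/O[Si](C)(C)C(C)(C)C)[C@@]1(C)CC[C@@](O[Si](CC)(CC)CC)(C(C)C)[C@@H]1CO | intermediate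
18 | (1R,2S,5R)-2-[(1E)-1-(tert-butyldimethylsilyloxy)-3-methylbuta-1,3-dien-1-yl]-2-methyl-5-(propan-2-yl)-5-(triethylsilyloxy)cyclopentane-1-carbaldehyde (key-step precursor; C3 cis to C7) | C=C(C)/C=C(/O[Si](C)(C)C(C)(C)C)[C@@]1(C)CC[C@@](O[Si](CC)(CC)CC)(C(C)C)[C@@H]1C=O | intermediate
19 | difluoroboryl aldolate of 20 (C5–O–BF2) | O=C1C=C(C)C[C@H](OB(F)F)[C@@H]2[C@]1(C)CC[C@@]2(O[Si](CC)(CC)CC)C(C)C | intermediate
20 | ring A hydroxy enone, (5S,6S,7S,10R)-5-hydroxy-3,7-dimethyl-10-(propan-2-yl)-10-(triethylsilyloxy)bicyclo[5.3.0]dec-2-en-1-one (route numbering; trans-fused, 5α-OH) | O=C1C=C(C)C[C@H](O)[C@@H]2[C@]1(C)CC[C@@]2(O[Si](CC)(CC)CC)C(C)C | intermediate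
21 | 3,4-dimethoxybenzoyl chloride | COc1ccc(C(=O)Cl)cc1OC | starting material
22 | (5S,6S,7S,10R)-5-(3,4-dimethoxybenzoyloxy)-3,7-dimethyl-10-(propan-2-yl)-10-(triethylsilyloxy)bicyclo[5.3.0]dec-2-en-1-one (route numbering) | O=C1C=C(C)C[C@H](OC(=O)c3ccc(OC)c(OC)c3)[C@@H]2[C@]1(C)CC[C@@]2(O[Si](CC)(CC)CC)C(C)C | intermediate
23 | (1R,5S,6S,7S,10R)-5-(3,4-dimethoxybenzoyloxy)-3,7-dimethyl-10-(propan-2-yl)-10-(triethylsilyloxy)bicyclo[5.3.0]dec-2-en-1-ol (route numbering; 1α-OH, trans to the C7 methyl) | O[C@@H]1C=C(C)C[C@H](OC(=O)c3ccc(OC)c(OC)c3)[C@@H]2[C@]1(C)CC[C@@]2(O[Si](CC)(CC)CC)C(C)C | intermediate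
24 | angelic acid, (Z)-2-methylbut-2-enoic acid | C/C=C(/C)C(=O)O | starting material
25 | (Z)-2-methylbut-2-enoic 2,4,6-trichlorobenzoic anhydride | C/C=C(/C)C(=O)OC(=O)c1c(Cl)cc(Cl)cc1Cl | intermediate
26 | (1R,5S,6S,7S,10R)-5-(3,4-dimethoxybenzoyloxy)-3,7-dimethyl-10-(propan-2-yl)-10-(triethylsilyloxy)bicyclo[5.3.0]dec-2-en-1-yl (Z)-2-methylbut-2-enoate (route numbering) | C/C=C(/C)C(=O)O[C@@H]1C=C(C)C[C@H](OC(=O)c3ccc(OC)c(OC)c3)[C@@H]2[C@]1(C)CC[C@@]2(O[Si](CC)(CC)CC)C(C)C | intermediate
27 | CNP0142353.1, (1R,5S,6S,7S,10R)-5-(3,4-dimethoxybenzoyloxy)-10-hydroxy-3,7-dimethyl-10-(propan-2-yl)bicyclo[5.3.0]dec-2-en-1-yl (Z)-2-methylbut-2-enoate (route numbering) | C/C=C(/C)C(=O)O[C@@H]1C=C(C)C[C@H](OC(=O)c2ccc(OC)c(OC)c2)[C@@H]2[C@]1(C)CC[C@@]2(O)C(C)C | target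

Total step count: 17. Longest linear sequence: 17 steps, from 1 to 27.

Steps most likely to fail

1. Step 13. The dienol ether may add to the other face of the aldehyde, so that the C5 oxygen ends pseudo-axial on the β face. The fallback sets out from 18 and comes back at 22: the same closure then gives mainly the 5β-hydroxy epimer of 20 F1, and this alcohol is esterified with inversion under Mitsunobu conditions (3,4-dimethoxybenzoic acid, PPh3, diisopropyl azodicarboxylate, PhMe), which gives the 5α-veratrate 22 directly.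

2. Step 8. Opening of the iodonium ion beside the quaternary C7 may drift toward a free vinyl cation, with a 1,2-shift (ring expansion) or loss of the anti course, and with it loss of the (1E) geometry on which the closure depends. The fallback gives up the dienol ether, sets out from 11 and comes back at 20, passing over steps 8 to 13.
   - RuCl3 (cat.) with NaIO4 cleaves the alkyne to the C1 carboxylic acid F2.
   - Oxalyl chloride and then N,O-dimethylhydroxylamine give the Weinreb amide F3.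
   - 2-Methylallylmagnesium chloride gives the β,γ-unsaturated ketone F4.
   - i-Bu2AlH reduces the ketone and removes the pivalate, giving the diol F5.
   - Dess–Martin periodinane oxidises both alcohols to the keto aldehyde F6.
   - Me2AlCl in CH2Cl2 at −78 °C brings about a type 2 carbonyl-ene cyclisation, in which the 1,1-disubstituted alkene attacks the aldehyde through C4 and no enol ether geometry is involved, giving the exo-methylene ketol F7.
   - DBU moves the exocyclic alkene into conjugation with the C1 ketone and gives 20.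

3. Step 15. Hydride may be delivered on the α face, anti to the C7 methyl group, which gives the 1β alcohol. The fallback sets out from 22 and comes back at 23: NaBH4 with CeCl3·7H2O in MeOH (Luche reduction) is used to make the 1β alcohol F8 on purpose; Mitsunobu inversion with 4-nitrobenzoic acid, PPh3 and diisopropyl azodicarboxylate gives the 1α 4-nitrobenzoate F9; K2CO3 in MeOH at 0 °C cleaves this activated ester in preference to the veratrate and gives 23.

Further compounds

F1 | step 13 | (5R,6S,7S,10R)-5-hydroxy-3,7-dimethyl-10-(propan-2-yl)-10-(triethylsilyloxy)bicyclo[5.3.0]dec-2-en-1-one (5β-hydroxy epimer of 20) | O=C1C=C(C)C[C@@H](O)[C@@H]2[C@]1(C)CC[C@@]2(O[Si](CC)(CC)CC)C(C)C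
F2 | step 8 | (1S,2S,3R)-2-[(2,2-dimethylpropanoyloxy)methyl]-1-methyl-3-(propan-2-yl)-3-(triethylsilyloxy)cyclopentane-1-carboxylic acid | OC(=O)[C@@]1(C)CC[C@@](O[Si](CC)(CC)CC)(C(C)C)[C@@H]1COC(=O)C(C)(C)C
F3 | step 8 | N-methoxy-N-methyl amide of F2 (Weinreb amide) | CON(C)C(=O)[C@@]1(C)CC[C@@](O[Si](CC)(CC)CC)(C(C)C)[C@@H]1COC(=O)C(C)(C)C
F4 | step 8 | [(1S,2S,5R)-2-methyl-2-(3-methylbut-3-enoyl)-5-(propan-2-yl)-5-(triethylsilyloxy)cyclopentyl]methyl 2,2-dimethylpropanoate | C=C(C)CC(=O)[C@@]1(C)CC[C@@](O[Si](CC)(CC)CC)(C(C)C)[C@@H]1COC(=O)C(C)(C)C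
F5 | step 8 | 1-[(1S,2S,3R)-2-(hydroxymethyl)-1-methyl-3-(propan-2-yl)-3-(triethylsilyloxy)cyclopentyl]-3-methylbut-3-en-1-ol (either configuration at the carbinol) | C=C(C)CC(O)[C@@]1(C)CC[C@@](O[Si](CC)(CC)CC)(C(C)C)[C@@H]1CO
F6 | step 8 | (1R,2S,5R)-2-methyl-2-(3-methylbut-3-enoyl)-5-(propan-2-yl)-5-(triethylsilyloxy)cyclopentane-1-carbaldehyde | C=C(C)CC(=O)[C@@]1(C)CC[C@@](O[Si](CC)(CC)CC)(C(C)C)[C@@H]1C=O
F7 | step 8 | (5S,6S,7S,10R)-5-hydroxy-7-methyl-3-methylidene-10-(propan-2-yl)-10-(triethylsilyloxy)bicyclo[5.3.0]decan-1-one (route numbering) | O=C1CC(=C)C[C@H](O)[C@@H]2[C@]1(C)CC[C@@]2(O[Si](CC)(CC)CC)C(C)C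
F8 | step 15 | (1S,5S,6S,7S,10R)-5-(3,4-dimethoxybenzoyloxy)-3,7-dimethyl-10-(propan-2-yl)-10-(triethylsilyloxy)bicyclo[5.3.0]dec-2-en-1-ol (1β-hydroxy epimer of 23) | O[C@H]1C=C(C)C[C@H](OC(=O)c3ccc(OC)c(OC)c3)[C@@H]2[C@]1(C)CC[C@@]2(O[Si](CC)(CC)CC)C(C)C
F9 | step 15 | (1R,5S,6S,7S,10R)-5-(3,4-dimethoxybenzoyloxy)-3,7-dimethyl-10-(propan-2-yl)-10-(triethylsilyloxy)bicyclo[5.3.0]dec-2-en-1-yl 4-nitrobenzoate | O=C(O[C@@H]1C=C(C)C[C@H](OC(=O)c3ccc(OC)c(OC)c3)[C@@H]2[C@]1(C)CC[C@@]2(O[Si](CC)(CC)CC)C(C)C)c4ccc(cc4)[N+](=O)[O-]
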